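**Strategy**

The whole route converges on a ring-closing metathesis that forms the C4=C5 alkene of the cyclohexene ring A (core numbering: C1 quaternary oxirane carbon, C2 OMe, C3 OBz, C4=C5, C6 oxirane CH, O7). Its precursor is an acyclic 1,7-diene carrying everything else: the cis-configured trisubstituted vinyl oxirane (C1, C6), the C2 methyl ether and both benzoates, so one operation closes the carbocycle and delivers the target. The step exploits the cis oxirane, which holds the two vinyl-terminated arms on one side. The diene is built from a butenolide (locks the alkene geometry), an alkoxyallylboration (C2, C3) and a tartrate-controlled epoxidation (C1, C6).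

Key step: step 11

Remark: 1 is used as its commercial dimer; allyl methoxymethyl ether 9 and (−)-B-methoxydiisopinocampheylborane, (−)-Ipc2BOMe, made from (+)-α-pinene, are taken as catalogue reagents. The stereochemical assignments in steps 6 and 9 rest on the usual facial models for these reagents.

**Route**

Step 1
Reactants: 1 1,3-dihydroxyacetone; 2 ethyl (triphenylphosphoranylidene)acetate
Product: 4 4-(hydroxymethyl)furan-2(5H)-one, via hydroxy enoate 3 (not isolated)
Conditions: CH2Cl2, rt, 16 h
Reagents that add atoms: none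
Why: Wittig olefination of the symmetrical ketone by the stabilized ylide should give enoate 3, in which one of the two equivalent hydroxymethyl groups is necessarily cis to the ester and lactonizes in the flask; no stereocentre is formed.

Step 2
Reactants: 4 4-(hydroxymethyl)furan-2(5H)-one
Product: 5 4-[(methoxymethoxy)methyl]furan-2(5H)-one
Conditions: MOMCl, iPr2NEt, CH2Cl2, 0 °C to rt
Reagents that add atoms: chloromethyl methyl ether, COCCl
Why: Williamson-type O-alkylation of the primary alcohol by the α-chloro ether under amine base; an alkoxymethyl ether is chosen because, unlike a silyl or acyl group, it cannot migrate between the two primary oxygens later and so cannot scramble the alkene geometry.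

Step 3
Reactants: 5 4-[(methoxymethoxy)methyl]furan-2(5H)-one
Product: 6 4-[(methoxymethoxy)methyl]-2,5-dihydrofuran-2-ol (racemic lactol)
Conditions: iBu2AlH (1.1 equiv), CH2Cl2, −78 °C; aq. potassium sodium tartrate
Reagents that add atoms: none
Why: Partial reduction of a lactone to the lactol, the tetrahedral aluminium hemiacetal surviving at −78 °C until work-up; the lactol carbon is a transient stereocentre of no consequence.

Step 4
Reactants: 6 4-[(methoxymethoxy)methyl]-2,5-dihydrofuran-2-ol
Product: 7 (2E)-2-[(methoxymethoxy)methyl]penta-2,4-dien-1-ol (free CH2OH cis to the vinyl group)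
Conditions: Ph3PCH3Br, KN(SiMe3)2 (2.5 equiv each), THF, 0 °C to rt
Reagents that add atoms: methylenetriphenylphosphorane (made in the flask from Ph3PCH3Br and KN(SiMe3)2), C=P(c1ccccc1)(c1ccccc1)c1ccccc1
Why: Wittig methylenation of the open hydroxy-aldehyde tautomer of the lactol; the trisubstituted alkene geometry is inherited from the five-membered ring, so the liberated hydroxymethyl group should be cis to the new vinyl group.

Step 5
Reactants: 7 (2E)-2-[(methoxymethoxy)methyl]penta-2,4-dien-1-ol
Product: 8 (2Z)-2-[(methoxymethoxy)methyl]penta-2,4-dienal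
Conditions: Dess–Martin periodinane, NaHCO3, CH2Cl2, 0 °C; used at once
Reagents that add atoms: none
Why: Dess–Martin oxidation of a primary allylic alcohol under buffered, non-isomerizing conditions; the aldehyde is carried forward immediately so that the formyl group stays cis to the vinyl group.

Step 6
Reactants: 8 (2Z)-2-[(methoxymethoxy)methyl]penta-2,4-dienal; 9 allyl methoxymethyl ether
Product: 11 (3R,4R,5Z)-3-(methoxymethoxy)-5-[(methoxymethoxy)methyl]octa-1,5,7-trien-4-ol, via allylborane 10 (not isolated)
Conditions: 9, sec-BuLi, THF, −78 °C; (−)-Ipc2BOMe; BF3·OEt2; then 8, −78 °C; NaOH, H2O2, 0 °C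
Reagents that add atoms: none
Why: Brown alkoxyallylboration through a chair Zimmerman–Traxler transition state: the (Z)-enol ether geometry of 10 should give the syn (threo) 3,4-relationship, and the isopinocampheyl groups from (+)-α-pinene should direct attack to the si face of the aldehyde, setting C4 and C3 of 11 (the future C2 and C3 of the target) both as R.

Step 7
Reactants: 11 (3R,4R,5Z)-3-(methoxymethoxy)-5-[(methoxymethoxy)methyl]octa-1,5,7-trien-4-ol
Product: 12 (3R,4R,5Z)-4-methoxy-3-(methoxymethoxy)-5-[(methoxymethoxy)methyl]octa-1,5,7-triene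
Conditions: NaH, MeI, THF, 0 °C to rt
Reagents that add atoms: iodomethane, CI
Why: Williamson ether synthesis on the secondary alkoxide, with no ester or epoxide yet present to interfere; no stereocentre is touched.

Step 8
Reactants: 12 (3R,4R,5Z)-4-methoxy-3-(methoxymethoxy)-5-[(methoxymethoxy)methyl]octa-1,5,7-triene
Product: 13 (3R,4R,5Z)-5-(hydroxymethyl)-4-methoxyocta-1,5,7-trien-3-ol
Conditions: Me2BBr (3 equiv), CH2Cl2, −78 °C; then THF/sat. aq. NaHCO3
Reagents that add atoms: none
Why: Lewis-acid cleavage of both formaldehyde acetals by the bromoborane at −78 °C through α-bromo ethers that hydrolyse on bicarbonate work-up; the low temperature should spare the allylic methyl ether and the diene.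

Step 9
Reactants: 13 (3R,4R,5Z)-5-(hydroxymethyl)-4-methoxyocta-1,5,7-trien-3-ol
Product: 14 (3R,4S)-4-[(2R,3R)-3-ethenyl-2-(hydroxymethyl)oxiran-2-yl]-4-methoxybut-1-en-3-ol
Conditions: Ti(OiPr)4 (20 mol%), D-(−)-diisopropyl tartrate (24 mol%), t-BuOOH, 4 Å MS, CH2Cl2, −20 °C
Reagents that add atoms: tert-butyl hydroperoxide, CC(C)(C)OO
Why: Katsuki–Sharpless asymmetric epoxidation directed by the primary allylic alcohol and regioselective for the adjacent trisubstituted alkene of the dienol; D-(−)-tartrate should deliver oxygen to the face that gives the (2R,3R)-oxirane (the sense that converts (E)-hex-2-en-1-ol into its 2R,3R epoxide), and the alkene geometry places the methoxy-bearing arm and the vinyl group cis on the oxirane.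

Step 10
Reactants: 14 (3R,4S)-4-[(2R,3R)-3-ethenyl-2-(hydroxymethyl)oxiran-2-yl]-4-methoxybut-1-en-3-ol
Product: 15 [(2R,3R)-2-[(1S,2R)-2-(benzoyloxy)-1-methoxybut-3-en-1-yl]-3-ethenyloxiran-2-yl]methyl benzoate
Conditions: BzCl, Et3N, DMAP (cat.), CH2Cl2, 0 °C
Reagents that add atoms: benzoyl chloride, O=C(Cl)c1ccccc1
Why: DMAP-catalysed acylation of the primary and the secondary allylic alcohol under basic conditions that should leave the vinyl oxirane intact; no stereocentre is touched.

Step 11
Reactants: 15 [(2R,3R)-2-[(1S,2R)-2-(benzoyloxy)-1-methoxybut-3-en-1-yl]-3-ethenyloxiran-2-yl]methyl benzoate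
Product: 16 [(1R,2S,3R,6R)-3-(benzoyloxy)-2-methoxy-7-oxabicyclo[4.1.0]hept-4-en-1-yl]methyl benzoate (target)
Conditions: second-generation Grubbs catalyst (H2IMes)(PCy3)Cl2Ru=CHPh (5 mol%), CH2Cl2 (0.005 M), 40 °C
Reagents that add atoms: none
Why: Ring-closing olefin metathesis by the Chauvin mechanism: the ruthenium benzylidene exchanges with one terminal vinyl group, the resulting alkylidene forms a ruthenacyclobutane with the second vinyl group and cycloreverts to the C4=C5 alkene with loss of ethylene. The closest known reaction type is the ring-closing metathesis of oxygenated 1,7-dienes, vinyl oxiranes included, to cyclohexene polyol derivatives. Ring A is closed as a six-membered carbocycle by joining the two terminal alkene carbons, and the ring size enforces the Z alkene. No stereocentre is formed; C1, C2, C3 and C6 are carried unchanged from 15. The step needs cyclization to win over intermolecular cross-metathesis and must leave the vinyl oxirane and the allylic benzoate untouched; high dilution, the cis oxirane that holds both arms on one face, the neutral Lewis-acid-free medium and the irreversible escape of ethylene should secure this.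

**Compound list**

1 | 1,3-dihydroxyacetone (used as its commercial dimer) | OCC(=O)CO | starting material
2 | ethyl (triphenylphosphoranylidene)acetate | CCOC(=O)C=P(c1ccccc1)(c1ccccc1)c1ccccc1 | starting material
3 | ethyl 4-hydroxy-3-(hydroxymethyl)but-2-enoate | CCOC(=O)C=C(CO)CO | intermediate
4 | 4-(hydroxymethyl)furan-2(5H)-one | O=C1OCC(CO)=C1 | intermediate
5 | 4-[(methoxymethoxy)methyl]furan-2(5H)-one | O=C1OCC(COCOC)=C1 | intermediate
6 | 4-[(methoxymethoxy)methyl]-2,5-dihydrofuran-2-ol (racemic lactol) | OC1OCC(COCOC)=C1 | intermediate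
7 | (2E)-2-[(methoxymethoxy)methyl]penta-2,4-dien-1-ol | OC/C(COCOC)=C\C=C | intermediate
8 | (2Z)-2-[(methoxymethoxy)methyl]penta-2,4-dienal | O=C/C(COCOC)=C\C=C | intermediate
9 | allyl methoxymethyl ether | C=CCOCOC | starting material
10 | [(Z)-3-(methoxymethoxy)allyl]diisopinocampheylborane (both isopinocampheyl groups from (+)-α-pinene) | COCO/C=C\CB([C@@H]1C[C@@H]2C[C@H]([C@H]1C)C2(C)C)[C@@H]3C[C@@H]4C[C@H]([C@H]3C)C4(C)C | intermediate
11 | (3R,4R,5Z)-3-(methoxymethoxy)-5-[(methoxymethoxy)methyl]octa-1,5,7-trien-4-ol | O[C@@H]([C@H](OCOC)C=C)/C(COCOC)=C\C=C | intermediate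
12 | (3R,4R,5Z)-4-methoxy-3-(methoxymethoxy)-5-[(methoxymethoxy)methyl]octa-1,5,7-triene | CO[C@@H]([C@H](OCOC)C=C)/C(COCOC)=C\C=C | intermediate
13 | (3R,4R,5Z)-5-(hydroxymethyl)-4-methoxyocta-1,5,7-trien-3-ol | CO[C@@H]([C@H](O)C=C)/C(CO)=C\C=C | intermediate
14 | (3R,4S)-4-[(2R,3R)-3-ethenyl-2-(hydroxymethyl)oxiran-2-yl]-4-methoxybut-1-en-3-ol | CO[C@@H]([C@H](O)C=C)[C@]1(CO)O[C@@H]1C=C | intermediate
15 | [(2R,3R)-2-[(1S,2R)-2-(benzoyloxy)-1-methoxybut-3-en-1-yl]-3-ethenyloxiran-2-yl]methyl benzoate | CO[C@@H]([C@H](OC(=O)c1ccccc1)C=C)[C@]1(COC(=O)c2ccccc2)O[C@@H]1C=C | intermediate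
16 | [(1R,2S,3R,6R)-3-(benzoyloxy)-2-methoxy-7-oxabicyclo[4.1.0]hept-4-en-1-yl]methyl benzoate | CO[C@H]1[C@H](OC(=O)c2ccccc2)C=C[C@H]2O[C@]21COC(=O)c1ccccc1 | target

Total step count: 11. Longest linear sequence: 11 steps.

**Steps most likely to fail**

1. Step 6 (with the short-lived aldehyde 8). The α-branched (2Z)-dienal may isomerize to the more stable 2E isomer, or drift through reversible 6π closure to a 2H-pyran, before the C–C bond forms. That would put the wrong arm cis to the vinyl group on the later oxirane. The fallback forms the same bond while the alkene is still locked in the five-membered ring. It sets out from 5: soft enolization (TBSOTf, Et3N) should give tert-butyl({4-[(methoxymethoxy)methyl]furan-2-yl}oxy)dimethylsilane F1. A catalytic asymmetric vinylogous Mukaiyama aldol addition to acrolein follows (Ti(OiPr)4 with the BINOL enantiomer that leads to the 5R,1′R adduct, then dilute HCl to cleave the silyl aldolate). It should give the threo butenolide (5R)-5-[(1R)-1-hydroxyprop-2-en-1-yl]-4-[(methoxymethoxy)methyl]furan-2(5H)-one F2. MOMCl/iPr2NEt should then give (5R)-5-[(1R)-1-(methoxymethoxy)prop-2-en-1-yl]-4-[(methoxymethoxy)methyl]furan-2(5H)-one F3. iBu2AlH at −78 °C should give the lactol (5R)-5-[(1R)-1-(methoxymethoxy)prop-2-en-1-yl]-4-[(methoxymethoxy)methyl]-2,5-dihydrofuran-2-ol F4. Wittig methylenation (Ph3P=CH2) opens F4 and comes back to the route at 11.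

2. Step 8. The bromoborane may ionize the allylic C–O bonds (the dienylic C4–OMe or the C3 acetal oxygen), with loss or allylic transposition of the methyl ether and erosion of configuration. The fallback replaces both acetals by fluoride-labile groups so that no acid is needed. It sets out from 4: SEMCl/iPr2NEt should give 4-({[2-(trimethylsilyl)ethoxy]methoxy}methyl)furan-2(5H)-one F5. iBu2AlH should give the lactol 4-({[2-(trimethylsilyl)ethoxy]methoxy}methyl)-2,5-dihydrofuran-2-ol F6. Wittig methylenation should give (2E)-2-({[2-(trimethylsilyl)ethoxy]methoxy}methyl)penta-2,4-dien-1-ol F7, and Dess–Martin oxidation (2Z)-2-({[2-(trimethylsilyl)ethoxy]methoxy}methyl)penta-2,4-dienal F8. Allyl [2-(trimethylsilyl)ethoxy]methyl ether, treated as in step 6, should give [(Z)-3-{[2-(trimethylsilyl)ethoxy]methoxy}allyl]diisopinocampheylborane F9. This adds to F8 to give (3R,4R,5Z)-3-{[2-(trimethylsilyl)ethoxy]methoxy}-5-({[2-(trimethylsilyl)ethoxy]methoxy}methyl)octa-1,5,7-trien-4-ol F10. NaH/MeI should give (3R,4R,5Z)-4-methoxy-3-{[2-(trimethylsilyl)ethoxy]methoxy}-5-({[2-(trimethylsilyl)ethoxy]methoxy}methyl)octa-1,5,7-triene F11. Bu4NF in DMPU (4 Å MS, 60 °C) should remove both groups under basic, non-ionizing conditions and come back to the route at 13.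

3. Step 9. Facial selectivity may be poor if the C4 stereocentre opposes the tartrate (mismatched pairing). The free secondary allylic alcohol may compete for titanium, and the titanium alkoxide may open the vinyl epoxy alcohol once formed. The fallback removes the directing hydroxyl groups and uses a reagent-controlled dioxirane epoxidation. It sets out from 13: BzCl/Et3N/DMAP should give (3R,4R,5Z)-5-[(benzoyloxy)methyl]-4-methoxyocta-1,5,7-trien-3-yl benzoate F12. Shi epoxidation then uses the fructose-derived ketone catalyst (the enantiomer that delivers oxygen to the required face), KHSO5 (as 2KHSO5·KHSO4·K2SO4) and K2CO3 in MeCN/dimethoxymethane/H2O at 0 °C. It should oxidize only the trisubstituted alkene of the diene and come back to the route at 15.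

**Further compounds**

F1 | step 6 | tert-butyl({4-[(methoxymethoxy)methyl]furan-2-yl}oxy)dimethylsilane | COCOCc1coc(O[Si](C)(C)C(C)(C)C)c1
F2 | step 6 | (5R)-5-[(1R)-1-hydroxyprop-2-en-1-yl]-4-[(methoxymethoxy)methyl]furan-2(5H)-one | O=C1C=C(COCOC)[C@H]([C@H](O)C=C)O1
F3 | step 6 | (5R)-5-[(1R)-1-(methoxymethoxy)prop-2-en-1-yl]-4-[(methoxymethoxy)methyl]furan-2(5H)-one | O=C1C=C(COCOC)[C@H]([C@H](OCOC)C=C)O1
F4 | step 6 | (5R)-5-[(1R)-1-(methoxymethoxy)prop-2-en-1-yl]-4-[(methoxymethoxy)methyl]-2,5-dihydrofuran-2-ol | OC1C=C(COCOC)[C@H]([C@H](OCOC)C=C)O1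
F5 | step 8 | 4-({[2-(trimethylsilyl)ethoxy]methoxy}methyl)furan-2(5H)-one | O=C1OCC(COCOCC[Si](C)(C)C)=C1
F6 | step 8 | 4-({[2-(trimethylsilyl)ethoxy]methoxy}methyl)-2,5-dihydrofuran-2-ol | OC1OCC(COCOCC[Si](C)(C)C)=C1
F7 | step 8 | (2E)-2-({[2-(trimethylsilyl)ethoxy]methoxy}methyl)penta-2,4-dien-1-ol | OC/C(COCOCC[Si](C)(C)C)=C\C=C
F8 | step 8 | (2Z)-2-({[2-(trimethylsilyl)ethoxy]methoxy}methyl)penta-2,4-dienal | O=C/C(COCOCC[Si](C)(C)C)=C\C=C
F9 | step 8 | [(Z)-3-{[2-(trimethylsilyl)ethoxy]methoxy}allyl]diisopinocampheylborane | C[Si](C)(C)CCOCO/C=C\CB([C@@H]1C[C@@H]2C[C@H]([C@H]1C)C2(C)C)[C@@H]3C[C@@H]4C[C@H]([C@H]3C)C4(C)C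
F10 | step 8 | (3R,4R,5Z)-3-{[2-(trimethylsilyl)ethoxy]methoxy}-5-({[2-(trimethylsilyl)ethoxy]methoxy}methyl)octa-1,5,7-trien-4-ol | O[C@@H]([C@H](OCOCC[Si](C)(C)C)C=C)/C(COCOCC[Si](C)(C)C)=C\C=C
F11 | step 8 | (3R,4R,5Z)-4-methoxy-3-{[2-(trimethylsilyl)ethoxy]methoxy}-5-({[2-(trimethylsilyl)ethoxy]methoxy}methyl)octa-1,5,7-triene | CO[C@@H]([C@H](OCOCC[Si](C)(C)C)C=C)/C(COCOCC[Si](C)(C)C)=C\C=C
F12 | step 9 | (3R,4R,5Z)-5-[(benzoyloxy)methyl]-4-methoxyocta-1,5,7-trien-3-yl benzoate | CO[C@@H]([C@H](OC(=O)c1ccccc1)C=C)/C(COC(=O)c2ccccc2)=C\C=C
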